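**The problem**

Compound 39 is a cis-fused hydrindan-2-one. Locants used throughout: C1–C3, C3a, C4–C7, C7a for the bicycle; C8 and C9 for the chain on C7 (C8 on the ring, C9 the future ester carbon); C10 for the carbinol carbon on C1; α is the face of H3a and H7a, β the opposite face. There are nine stereocentres: six contiguous ring centres (C1, C7a, C3a, C7, C6, C5), the exocyclic C10 and C8, and one in the 3-methylpentanoate. H1, H3a, H7 and H7a are all α, so the C1 arm, the C7 glycidate and the C6 ester crowd the concave β face, while the C5 ester is α. The ring fusion can relay to C7 (cycloaddition) and to C5/C6 (reagents arrive from the α face), but C10 and C8 lie outside the ring and need a chiral-pool or reagent source. The molecule is fragile: C2=O with the C10 acetate is a β-acyloxy ketone that eliminates with base, C1 can epimerise to the more stable trans arrangement, four different esters are present, and the terminal glycidate epoxide does not survive strong acid. A free C6 hydroxyl beside a C9 carboxyl would close a γ-lactone, and an ether oxygen on C9 can capture a cation at C6, so the order of events on that flank is dictated. The handle for the key step is the aldol unit C2(=O)–C1–C10(O): it is the retron of a 2,3-epoxy alcohol rearrangement in which the C2–C7a bond of a cyclobutanol moves to C1, and the cis-bicyclo[4.2.0]octenone this requires is a Diels–Alder adduct of cyclobutenone.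

**Retrosynthesis**

C2 carbonyl. The ketone of 39 is unveiled last, from the silyl ether 37 via alcohol 38, because every base-mediated operation would otherwise act on a β-acetoxy ketone. Carrying C2 as a protected alcohol from 15 onward costs four steps but removes the elimination and C1-epimerisation pathways from the whole middle of the route.

Glycidate. The epoxide oxygen and the exocyclic carbon on C8 are cut: 37 comes from epoxy alcohol 35, this from allylic alcohol 34 by asymmetric epoxidation, and 34 from aldehyde 32 by α-methylenation (33) and reduction. Direct epoxidation of the corresponding 2-substituted acrylate would be shorter but would leave C8 to substrate control; an allylic alcohol allows reagent control. The chain is raised to the acid level only after O6 is acylated (30), so that no hydroxy acid able to lactonise ever exists.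

Ring esters. The C5–O and C6–O acyl bonds are cut in turn. Diester 30 comes from 27 by acylation of the hindered 6β-hydroxyl, and the 5α-ester of 26 from the 5β-alcohol 24 by inversion with acid 25. Inversion is accepted because hydride can only reach the C5 ketone of 23 from the α face; it installs the ester and corrects the centre in one step.

C4 methylene and ring oxygens. The exocyclic carbon is cut from enone 23, which leads back to ketone 20 and α-ketol 19. The C5 carbonyl and the 6β-oxygen come from β-epoxide 17 and hence from alkene 15. Allylic oxidation at C4 was considered but would compete with abstraction of the tertiary H7. The β-oxygen at C6 cannot be introduced by direct attack on the crowded face, so it enters as water during trans-diaxial bromohydrin formation; the epoxide is then opened at C5 from the open α face.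

Masking. Alkene 15 is the key-step product 12 after acetylation of both hydroxyls (13), reduction of C2 (14) and silylation. The C9 oxygen is carried as an acetate here because an ether there would cyclise onto the bromonium ion.

Key disconnection. The C1–C7a bond of 12 is cut and C2–C7a restored, giving the cis-epoxy cyclobutanol 11. This removes one ring size, trades the base-labile aldol for a stable epoxy alcohol, and converts the contra-steric C1 centre into an epoxide configuration. The forward reaction must be anti-stereospecific and must move C7a, not C3.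

Epoxy alcohol. The C1–C2 bond of 11 is cut to ketone 6 and an oxiranyl anion. Adding a (Z)-propenyl group and epoxidising afterwards was set aside: conformational analysis suggests a hydroxyl-directed oxidant would approach from the side remote from the C7 chain, which is the unwanted C1/C10 pair, and an undirected oxidant would not distinguish the ring alkene. Instead the epoxide arrives intact as lithiated epoxysilane 9, made from silane 8 and ultimately (S)-2-methyloxirane 7. The silyl group makes the anion configurationally stable and places the cyclobutane cis to the methyl group; fluoride then removes it (10 to 11).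

Bicycle. The two ring bonds of 6 are cut to cyclobutenone 3 and silyl dienyl ether 5 in an endo, "ortho" Diels–Alder reaction that sets C3a, C7a and C7 at once. Compound 3 comes from acid 1 via bromide 2, and 5 from dienol 4. The six-carbon dienol is preferred over a pentadienol because its chain already holds both C8 and C9.

**Roads not taken**

Alternative 1: The cut is C7–C7a and C1–C10, made by intramolecular [2+2] photocycloaddition of a tethered dioxinone to a cyclopentene, giving cyclobutane photoadduct A1; a de Mayo retro-aldol would then open the four-membered ring. Its real merit is that the tether already carries a C4 ketal and differentiated oxygens at C5 and C6. That is better than the chosen plan, which spends eight steps on C4–C6. Against this, fragmentation of A1 leaves C7 bearing a carboxyl carbon directly, so C8 arrives at the wrong oxidation level and two more carbons must be added to build the glycidate. C10 arrives as a methyl ketone, so its configuration must be set by a later reduction, and C1, now α to that ketone, can drift to the trans arrangement. The tether stereocentres must be set by acyclic methods first, and the photochemical step scales poorly. The chosen plan sets C1 and C10 together, stereospecifically and without base, and pays for that with a longer C4–C6 sequence.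

Alternative 2: The cut is C7–C8 and C4–C12 (C12 being the exocyclic methylene carbon), made by oxidative dearomatisation of a phenol in methanol and intramolecular Diels–Alder capture by a tethered silyloxyacrylate, giving bridged bicyclo[2.2.2]octenone lactone A2. It builds complexity quickly from an arene, brings oxygen to C5 and C6 and the C8–C9 ester unit in one step, and lets the C10 stereocentre steer through the lactone tether; in carbon economy it is superior to the chosen plan. Its weak points are structural. A2 contains a C8–C12 bond that the target lacks and that must be fragmented. The ring fusion is a tetrasubstituted C3a=C7a alkene that must be hydrogenated cis from one defined face of a hindered bicycle. The ketone/ketal pair must be turned into a trans-diol with two different esters. The chosen plan obtains the cis ring fusion and C7 directly from an endo cycloaddition and has no C–C bond to break again; this certainty is what it sets against the faster build-up of A2.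

Alternative 3: The cut is C7–C7a, made by intramolecular Sakurai conjugate allylation of a 2-substituted cyclopentenone, with C1 set by kinetic protonation of the aluminium enolate, giving hydrindanone A3. This is the most convergent route: A3 already carries both ring esters, the C4 methylene and the acrylate, so only epoxidation and a silyl-to-acetate exchange remain. If it worked it would be clearly shorter than the chosen plan. The doubts are mechanistic. The aluminium enolate has a β-silyloxy group at C10 and can eliminate. The C5 ester is allylic to the C4 alkene and exposed to a strong Lewis acid. Three stereocentres (C7a, C7, C1) depend on a single transition state plus a protonation that must give the less stable C1 epimer. The final acrylate epoxidation would set C8 under substrate control next to a base-sensitive β-silyloxy ketone. The chosen plan is longer but fixes C1/C10 by a stereospecific shift and C8 by a reagent-controlled epoxidation.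

Key step: step 8

Assumption: the (S)-configured oxazaborolidinium catalyst in step 4 is taken to favour the (1S,5S,6R) adduct by analogy with its behaviour toward other cyclic enones; if the sense is opposite, the (R)-catalyst is used.
Assumption: (E)-hexa-3,5-dien-1-ol, (S)-3-methylpentanoic acid and (E)-3-methylpent-2-enoic acid are taken as purchasable.

**Steps**

Step 1
Reactants: 1 3-oxocyclobutane-1-carboxylic acid
Product: 2 3-bromocyclobutan-1-one
Conditions: HgO, Br2, CH2Cl2, reflux
Reagents that add atoms: bromine, BrBr
Why: Hunsdiecker bromodecarboxylation (mercuric oxide variant): the acyl hypobromite loses CO2 and the alkyl radical is trapped by bromine; the ketone is a spectator.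

Step 2
Reactants: 2 3-bromocyclobutan-1-one
Product: 3 cyclobut-2-en-1-one
Conditions: n-Bu3N, neat, rt; distilled into cold CH2Cl2
Reagents that add atoms: none
Why: Dehydrobromination of a β-bromo ketone (E1cB) by a tertiary amine; the enone is kept cold in solution and used at once because it oligomerises.

Step 3
Reactants: 4 (E)-hexa-3,5-dien-1-ol
Product: 5 tert-butyl[(E)-hexa-3,5-dien-1-yloxy]dimethylsilane
Conditions: t-BuMe2SiCl, imidazole, CH2Cl2, 0 °C → rt
Reagents that add atoms: tert-butyldimethylsilyl chloride, CC(C)(C)[Si](C)(C)Cl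
Why: Standard silylation of a primary alcohol; the ether keeps the hydroxyl away from the acidic catalyst and the organolithium of the next steps.

Step 4
Reactants: 3 cyclobut-2-en-1-one; 5 tert-butyl[(E)-hexa-3,5-dien-1-yloxy]dimethylsilane
Product: 6 (1S,5S,6R)-5-[2-(tert-butyldimethylsilyloxy)ethyl]bicyclo[4.2.0]oct-3-en-7-one
Conditions: (S)-3,3-diphenyl-1-(2-methylphenyl)tetrahydro-1H,3H-pyrrolo[1,2-c][1,3,2]oxazaborole (20 mol %), Tf2NH (20 mol %), CH2Cl2, −78 °C
Reagents that add atoms: none
Why: Catalytic enantioselective Diels–Alder reaction of a strained cyclic enone; the substituted diene terminus bonds to the enone α-carbon ("ortho") and the endo transition state places the (E)-substituent cis to the cyclobutanone, which sets C3a, C7a and C7 relative to one another, while the chiral boron Lewis acid selects the enone face.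

Step 5
Reactants: 7 (S)-2-methyloxirane
Product: 8 trimethyl[(2S,3S)-3-methyloxiran-2-yl]silane
Conditions: lithium 2,2,6,6-tetramethylpiperidide, Me3SiCl (in situ), THF, −78 → 0 °C
Reagents that add atoms: chlorotrimethylsilane, C[Si](C)(C)Cl
Why: Direct α-lithiation of a terminal epoxide by a hindered lithium amide with in situ silylation; the hydrogen trans to the methyl group is removed, so the silyl group ends trans and the methyl-bearing centre (future C10) comes unchanged from the chiral pool.

Step 6
Reactants: 8 trimethyl[(2S,3S)-3-methyloxiran-2-yl]silane; 6 (1S,5S,6R)-5-[2-(tert-butyldimethylsilyloxy)ethyl]bicyclo[4.2.0]oct-3-en-7-one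
Product: 10 5-[2-(tert-butyldimethylsilyloxy)ethyl]-7-[(3S)-3-methyl-2-(trimethylsilyl)oxiran-2-yl]-cis-bicyclo[4.2.0]oct-3-en-7-ol (7-OH on the concave face; methyl cis to the cyclobutane), via α-lithiated epoxysilane 9 (not isolated)
Conditions: s-BuLi, TMEDA, Et2O, −116 °C; then 6, −116 → −78 °C
Reagents that add atoms: none
Why: Generation and carbonyl addition of an α-silyl oxiranyllithium, which is configurationally stable at this temperature and reacts with retention, so the cyclobutane takes the place of the removed hydrogen, cis to the methyl group; the strained ketone is attacked from its convex face, which puts the new hydroxyl on the concave side.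

Step 7
Reactants: 10 5-[2-(tert-butyldimethylsilyloxy)ethyl]-7-[(3S)-3-methyl-2-(trimethylsilyl)oxiran-2-yl]-cis-bicyclo[4.2.0]oct-3-en-7-ol
Product: 11 5-(2-hydroxyethyl)-7-[(2S,3S)-3-methyloxiran-2-yl]-cis-bicyclo[4.2.0]oct-3-en-7-ol (cis-epoxide; 7-OH on the concave face)
Conditions: Bu4NF (3 equiv), wet THF, 0 °C → rt
Reagents that add atoms: none
Why: Fluoride-induced protodesilylation of an epoxysilane, assisted by the neighbouring hydroxyl and proceeding with retention, gives the cis-epoxide; the primary silyl ether is cleaved in the same operation.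

Step 8
Reactants: 11 5-(2-hydroxyethyl)-7-[(2S,3S)-3-methyloxiran-2-yl]-cis-bicyclo[4.2.0]oct-3-en-7-ol
Product: 12 (3aα,7aα)-1β-[(1S)-1-hydroxyethyl]-7β-(2-hydroxyethyl)-1,3,3a,4,7,7a-hexahydro-2H-inden-2-one
Conditions: BF3·OEt2 (2.2 equiv), CH2Cl2, −78 °C; then aq. NaHCO3
Reagents that add atoms: none
Why: BF3 binds the epoxide oxygen and weakens the C1–O bond; the antiperiplanar C2–C7a bond of the cyclobutanol shifts to C1 as C2 becomes the carbonyl, a concerted semipinacol 1,2-shift driven by release of four-ring strain. The closest known reaction type is the Lewis-acid rearrangement of 2,3-epoxy alcohols, including expansion of 1-oxiranylcyclobutanols to 2-(1-hydroxyalkyl)cyclopentanones. The cyclopentanone closes by ring expansion, the migrating carbon opening the epoxide in the exo sense from the side opposite to oxygen. The one new stereocentre, C1, is formed with inversion and so is dictated by the epoxide configuration that came from 7; C7a migrates with retention and C10 is untouched, which together give the contra-steric cis arrangement of the C1 arm and C7. The step needs migration of the ring-fusion carbon C7a rather than the methylene C3; the higher migratory aptitude of the more substituted carbon should secure this. It also needs strict anti stereospecificity, which the low temperature and the concerted pathway favour over a free C1 cation. The aldol is formed without base, so neither elimination nor C1 epimerisation can intervene, and the extra equivalent of Lewis acid allows for the two free hydroxyls.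

Step 9
Reactants: 12 (3aα,7aα)-1β-[(1S)-1-hydroxyethyl]-7β-(2-hydroxyethyl)-1,3,3a,4,7,7a-hexahydro-2H-inden-2-one
Product: 13 (3aα,7aα)-1β-[(1S)-1-acetoxyethyl]-7β-(2-acetoxyethyl)-1,3,3a,4,7,7a-hexahydro-2H-inden-2-one
Conditions: Ac2O, pyridine, DMAP (5 mol %), CH2Cl2, 0 °C
Reagents that add atoms: acetic anhydride, CC(=O)OC(C)=O
Why: Acylation of both hydroxyls under mild conditions; the C10 acetate is the one in the target, and the C9 acetate is a non-nucleophilic cover that cannot cyclise onto C6 later.

Step 10
Reactants: 13 (3aα,7aα)-1β-[(1S)-1-acetoxyethyl]-7β-(2-acetoxyethyl)-1,3,3a,4,7,7a-hexahydro-2H-inden-2-one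
Product: 14 (3aα,7aα)-1β-[(1S)-1-acetoxyethyl]-7β-(2-acetoxyethyl)-2,3,3a,4,7,7a-hexahydro-1H-inden-2β-ol
Conditions: NaBH4, CeCl3·7H2O, MeOH, −78 °C; AcOH quench
Reagents that add atoms: none
Why: Luche-type carbonyl reduction; hydride arrives from the convex α face to give the 2β-alcohol, the low temperature and acidic quench suppress acetyl migration and elimination, and this centre is erased again in step 28.

Step 11
Reactants: 14 (3aα,7aα)-1β-[(1S)-1-acetoxyethyl]-7β-(2-acetoxyethyl)-2,3,3a,4,7,7a-hexahydro-1H-inden-2β-ol
Product: 15 (3aα,7aα)-1β-[(1S)-1-acetoxyethyl]-7β-(2-acetoxyethyl)-2β-(tert-butyldimethylsilyloxy)-2,3,3a,4,7,7a-hexahydro-1H-indene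
Conditions: t-BuMe2SiOTf, 2,6-lutidine, CH2Cl2, −78 → 0 °C
Reagents that add atoms: tert-butyldimethylsilyl triflate, CC(C)(C)[Si](C)(C)OS(=O)(=O)C(F)(F)F
Why: Silylation of a hindered secondary alcohol with the silyl triflate; the bulky ether masks C2 through all enolate, hydride and Mitsunobu steps.

Step 12
Reactants: 15 (3aα,7aα)-1β-[(1S)-1-acetoxyethyl]-7β-(2-acetoxyethyl)-2β-(tert-butyldimethylsilyloxy)-2,3,3a,4,7,7a-hexahydro-1H-indene
Product: 17 5β,6β-epoxy derivative of 15 (octahydroindene), via 6α-bromo-5β-ol 16 (not isolated)
Conditions: NBS, DME/H2O (4:1), 0 °C; then DBU, CH2Cl2, rt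
Reagents that add atoms: water, O
Why: Bromohydrin formation followed by base closure: the bromonium ion forms on the open α face, water opens it trans-diaxially from the β face, and either regioisomeric bromohydrin closes to the same β-epoxide, which places oxygen on the crowded face without direct attack there.

Step 13
Reactants: 17 5β,6β-epoxy derivative of 15
Product: 19 6β-hydroxy-5-ketone (α-ketol), via 5α-alkoxysulfonium triflate 18 (not isolated)
Conditions: DMSO, TfOH (1.1 equiv), CH2Cl2, 0 °C → rt; then i-Pr2NEt, rt
Reagents that add atoms: dimethyl sulfoxide, CS(C)=O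
Why: Oxidative epoxide opening of the Kornblum/Swern type: DMSO attacks the protonated epoxide at C5 from the α face (diaxial opening through the chair that keeps the C7 chain equatorial, C6 being shielded), and base collapses the alkoxysulfonium ion to the C5 ketone while the C6–O bond stays β.

Step 14
Reactants: 19 6β-hydroxy-5-ketone
Product: 20 6β-(triethylsilyloxy)-5-ketone
Conditions: Et3SiOTf, 2,6-lutidine, CH2Cl2, −78 °C
Reagents that add atoms: triethylsilyl triflate, CC[Si](CC)(CC)OS(=O)(=O)C(F)(F)F
Why: Fast silylation of the axial α-ketol hydroxyl before it can epimerise; a silyl (not acyl) group is chosen so that no acyl transfer can occur to the enolate or to the cis alkoxide of the following steps.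

Step 15
Reactants: 20 6β-(triethylsilyloxy)-5-ketone
Product: 23 4-methylidene-6β-(triethylsilyloxy)-5-ketone, via 4α-(dimethylaminomethyl) ketone 21 (not isolated), via trimethylammoniomethyl iodide 22 (not isolated)
Conditions: LiN(SiMe3)2, THF, −78 °C; Me2N=CH2 I, −78 °C → rt; then MeI, CH2Cl2, rt; then aq. NaHCO3
Reagents that add atoms: dimethylmethylideneammonium iodide, C=[N+](C)C.[I-]
Why: Kinetic enolisation occurs at C4 (axial hydrogen; the C6 hydrogen is equatorial and flanked by the silyloxy group), the enolate undergoes a Mannich reaction with the iminium salt, and quaternisation–elimination gives the exocyclic enone; the amide base is too weak to deprotonate the acetates at −78 °C.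

Step 16
Reactants: 23 4-methylidene-6β-(triethylsilyloxy)-5-ketone
Product: 24 4-methylidene-6β-(triethylsilyloxy)-5β-ol
Conditions: NaBH4, CeCl3·7H2O, MeOH, −78 °C
Reagents that add atoms: none
Why: Luche 1,2-reduction of the enone; hydride adds axially from the open α face, anti to the axial C6 silyloxy group, giving the 5β-alcohol and leaving the exocyclic alkene in place.

Step 17
Reactants: 24 4-methylidene-6β-(triethylsilyloxy)-5β-ol; 25 (S)-3-methylpentanoic acid
Product: 26 5α-[(3S)-3-methylpentanoyloxy]-4-methylidene-6β-(triethylsilyloxy) derivative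
Conditions: PPh3, DIAD, toluene, 0 °C → rt
Reagents that add atoms: none
Why: Mitsunobu esterification with inversion: the carboxylate attacks C5 from the open α face, which installs the saturated ester and sets the trans relationship to O6 in one step; the cis silyl ether cannot participate.

Step 18
Reactants: 26 5α-[(3S)-3-methylpentanoyloxy]-4-methylidene-6β-(triethylsilyloxy) derivative
Product: 27 5α-[(3S)-3-methylpentanoyloxy]-4-methylidene-6β-ol
Conditions: HF·pyridine, pyridine, THF, 0 °C
Reagents that add atoms: none
Why: Selective desilylation: under buffered fluoride the triethylsilyl ether is cleaved much faster than the hindered secondary tert-butyldimethylsilyl ether at C2, and the esters are untouched.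

Step 19
Reactants: 27 5α-[(3S)-3-methylpentanoyloxy]-4-methylidene-6β-ol; 28 (E)-3-methylpent-2-enoic acid
Product: 30 6β-[(E)-3-methylpent-2-enoyloxy]-5α-[(3S)-3-methylpentanoyloxy]-4-methylidene derivative (C9 acetate), via mixed trichlorobenzoic anhydride 29 (not isolated)
Conditions: 2,4,6-trichlorobenzoyl chloride, Et3N, toluene, rt; then 27, DMAP, toluene, 40 °C
Reagents that add atoms: none
Why: Yamaguchi esterification: the preformed mixed anhydride with DMAP acylates the hindered axial alcohol, and avoiding an acid chloride with amine base prevents ketene formation and deconjugation of the enoate.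

Step 20
Reactants: 30 diester with C9 acetate
Product: 31 7β-(2-hydroxyethyl) diester
Conditions: Mg(OMe)2, MeOH, 0 °C
Reagents that add atoms: none
Why: Chemoselective transesterification: the unhindered primary acetate is methanolysed faster than the three secondary esters, which are all flanked by ring substituents.

Step 21
Reactants: 31 7β-(2-hydroxyethyl) diester
Product: 32 7β-(2-oxoethyl) diester (aldehyde)
Conditions: Dess–Martin periodinane, NaHCO3, CH2Cl2, 0 °C → rt
Reagents that add atoms: none
Why: Dess–Martin oxidation of a primary alcohol under buffered, non-basic conditions; no β-leaving group is available to the aldehyde, since O6 is three carbons from the carbonyl.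

Step 22
Reactants: 32 7β-(2-oxoethyl) diester
Product: 33 7β-(3-oxoprop-1-en-2-yl) diester (2-substituted acrolein)
Conditions: 37% aq. CH2O, pyrrolidine (10 mol %), propionic acid (10 mol %), i-PrOH, 45 °C
Reagents that add atoms: formaldehyde, C=O
Why: Amine-catalysed α-methylenation of an aldehyde (enamine Mannich condensation, then elimination of the amine); the mild buffered conditions leave the esters and the silyl ether alone.

Step 23
Reactants: 33 7β-(3-oxoprop-1-en-2-yl) diester
Product: 34 7β-(3-hydroxyprop-1-en-2-yl) diester (allylic alcohol)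
Conditions: NaBH4, CeCl3·7H2O, MeOH, −78 °C
Reagents that add atoms: none
Why: Luche 1,2-reduction of the enal; the esters are inert at this temperature.

Step 24
Reactants: 34 7β-(3-hydroxyprop-1-en-2-yl) diester
Product: 35 7β-[(2S)-2-(hydroxymethyl)oxiran-2-yl] diester
Conditions: Ti(OiPr)4 (10 mol %), L-(+)-diethyl tartrate (12 mol %), t-BuOOH, 4 Å MS, CH2Cl2, −20 °C
Reagents that add atoms: tert-butyl hydroperoxide, CC(C)(C)OO
Why: Sharpless asymmetric epoxidation of a 2-substituted allylic alcohol; the L-(+)-tartrate delivers oxygen to the face that gives the (S)-epoxy alcohol (the (R)-glycidate after oxidation), under reagent control, and the other two alkenes are not allylic alcohols.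

Step 25
Reactants: 35 7β-[(2S)-2-(hydroxymethyl)oxiran-2-yl] diester
Product: 36 (2R)-oxirane-2-carboxylic acid (glycidic acid)
Conditions: 2,2,6,6-tetramethylpiperidin-1-oxyl (20 mol %), PhI(OAc)2 (2.2 equiv), MeCN/H2O (1:1), rt
Reagents that add atoms: water, O
Why: Oxoammonium-mediated oxidation of the primary alcohol through the aldehyde hydrate to the acid; the conditions spare the alkenes and the epoxide, and O6 is already acylated so no lactone can form.

Step 26
Reactants: 36 (2R)-oxirane-2-carboxylic acid
Product: 37 methyl (2R)-oxirane-2-carboxylate with 2β-silyl ether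
Conditions: Me3SiCHN2, MeOH/toluene (1:4), 0 °C
Reagents that add atoms: trimethylsilyldiazomethane, C[Si](C)(C)C=[N+]=[N-]
Why: Methyl esterification of a carboxylic acid with a diazoalkane under neutral conditions, which protects the acid-sensitive glycidic acid from self-opening.

Step 27
Reactants: 37 methyl (2R)-oxirane-2-carboxylate with 2β-silyl ether
Product: 38 2β-alcohol
Conditions: HF·pyridine, pyridine, THF, 0 °C → rt
Reagents that add atoms: none
Why: Fluoride desilylation under buffered acidic conditions; the electron-poor glycidate epoxide resists opening, and the absence of base prevents acetyl migration from O10 to O2.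

Step 28
Reactants: 38 2β-alcohol
Product: 39 methyl (2R)-2-[(1R,3aS,5R,6R,7R,7aR)-1-[(1S)-1-acetoxyethyl]-6-[(2E)-3-methylpent-2-enoyloxy]-4-methylidene-5-[(3S)-3-methylpentanoyloxy]-2-oxooctahydro-1H-inden-7-yl]oxirane-2-carboxylate
Conditions: Dess–Martin periodinane, CH2Cl2, 0 °C → rt
Reagents that add atoms: none
Why: Dess–Martin oxidation of the secondary alcohol under neutral conditions; the β-acetoxy ketone is generated only in the last step and never meets base.

**Compound list**

1 | 3-oxocyclobutane-1-carboxylic acid | O=C1CC(C1)C(=O)O | starting material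
2 | 3-bromocyclobutan-1-one | O=C1CC(Br)C1 | intermediate
3 | cyclobut-2-en-1-one | O=C1CC=C1 | intermediate
4 | (E)-hexa-3,5-dien-1-ol | C=C/C=C/CCO | starting material
5 | tert-butyl[(E)-hexa-3,5-dien-1-yloxy]dimethylsilane | C=C/C=C/CCO[Si](C)(C)C(C)(C)C | intermediate
6 | (1S,5S,6R)-5-[2-(tert-butyldimethylsilyloxy)ethyl]bicyclo[4.2.0]oct-3-en-7-one | O=C1C[C@@H]2CC=C[C@H](CCO[Si](C)(C)C(C)(C)C)[C@H]12 | intermediate
7 | (S)-2-methyloxirane | C[C@H]1CO1 | starting material
8 | trimethyl[(2S,3S)-3-methyloxiran-2-yl]silane | C[C@@H]1O[C@H]1[Si](C)(C)C | intermediate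
9 | α-lithiated epoxysilane (lithium cis to methyl) | C[C@@H]1O[C@@]1([Li])[Si](C)(C)C | intermediate (not isolated)
10 | silyl epoxy cyclobutanol adduct (7-OH concave; methyl cis to cyclobutane) | C[C@@H]1O[C@]1([Si](C)(C)C)[C@@]2(O)C[C@@H]3CC=C[C@H](CCO[Si](C)(C)C(C)(C)C)[C@H]23 | intermediate
11 | 5-(2-hydroxyethyl)-7-[(2S,3S)-3-methyloxiran-2-yl]-cis-bicyclo[4.2.0]oct-3-en-7-ol | C[C@@H]1O[C@@H]1[C@@]2(O)C[C@@H]3CC=C[C@H](CCO)[C@H]23 | intermediate
12 | (3aα,7aα)-1β-[(1S)-1-hydroxyethyl]-7β-(2-hydroxyethyl)-1,3,3a,4,7,7a-hexahydro-2H-inden-2-one | C1[C@H]2CC(=O)[C@@H]([C@H](C)O)[C@H]2[C@@H](CCO)C=C1 | intermediate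
13 | diacetate of 12 | C1[C@H]2CC(=O)[C@@H]([C@H](C)OC(C)=O)[C@H]2[C@@H](CCOC(C)=O)C=C1 | intermediate
14 | 2β-alcohol | C1[C@H]2C[C@@H](O)[C@@H]([C@H](C)OC(C)=O)[C@H]2[C@@H](CCOC(C)=O)C=C1 | intermediate
15 | 2β-tert-butyldimethylsilyl ether | C1[C@H]2C[C@@H](O[Si](C)(C)C(C)(C)C)[C@@H]([C@H](C)OC(C)=O)[C@H]2[C@@H](CCOC(C)=O)C=C1 | intermediate
16 | 6α-bromo-5β-ol | C1[C@H]2C[C@@H](O[Si](C)(C)C(C)(C)C)[C@@H]([C@H](C)OC(C)=O)[C@H]2[C@@H](CCOC(C)=O)[C@H](Br)[C@H]1O | intermediate (not isolated)
17 | 5β,6β-epoxide | C1[C@H]2C[C@@H](O[Si](C)(C)C(C)(C)C)[C@@H]([C@H](C)OC(C)=O)[C@H]2[C@@H](CCOC(C)=O)[C@H]3O[C@H]31 | intermediate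
18 | 5α-(dimethylsulfonio)oxy-6β-ol triflate | C1[C@H]2C[C@@H](O[Si](C)(C)C(C)(C)C)[C@@H]([C@H](C)OC(C)=O)[C@H]2[C@@H](CCOC(C)=O)[C@@H](O)[C@@H]1O[S+](C)C.[O-]S(=O)(=O)C(F)(F)F | intermediate (not isolated)
19 | 6β-hydroxy-5-ketone | C1[C@H]2C[C@@H](O[Si](C)(C)C(C)(C)C)[C@@H]([C@H](C)OC(C)=O)[C@H]2[C@@H](CCOC(C)=O)[C@@H](O)C1=O | intermediate
20 | 6β-(triethylsilyloxy)-5-ketone | C1[C@H]2C[C@@H](O[Si](C)(C)C(C)(C)C)[C@@H]([C@H](C)OC(C)=O)[C@H]2[C@@H](CCOC(C)=O)[C@@H](O[Si](CC)(CC)CC)C1=O | intermediate
21 | 4α-(dimethylaminomethyl) ketone | CN(C)C[C@@H]1[C@H]2C[C@@H](O[Si](C)(C)C(C)(C)C)[C@@H]([C@H](C)OC(C)=O)[C@H]2[C@@H](CCOC(C)=O)[C@@H](O[Si](CC)(CC)CC)C1=O | intermediate (not isolated)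
22 | trimethylammoniomethyl iodide | C[N+](C)(C)C[C@@H]1[C@H]2C[C@@H](O[Si](C)(C)C(C)(C)C)[C@@H]([C@H](C)OC(C)=O)[C@H]2[C@@H](CCOC(C)=O)[C@@H](O[Si](CC)(CC)CC)C1=O.[I-] | intermediate (not isolated)
23 | 4-methylidene-6β-(triethylsilyloxy)-5-ketone | C=C1[C@H]2C[C@@H](O[Si](C)(C)C(C)(C)C)[C@@H]([C@H](C)OC(C)=O)[C@H]2[C@@H](CCOC(C)=O)[C@@H](O[Si](CC)(CC)CC)C1=O | intermediate
24 | 4-methylidene-6β-(triethylsilyloxy)-5β-ol | C=C1[C@H]2C[C@@H](O[Si](C)(C)C(C)(C)C)[C@@H]([C@H](C)OC(C)=O)[C@H]2[C@@H](CCOC(C)=O)[C@@H](O[Si](CC)(CC)CC)[C@H]1O | intermediate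
25 | (S)-3-methylpentanoic acid | OC(=O)C[C@@H](C)CC | starting material
26 | 5α-[(3S)-3-methylpentanoyloxy]-6β-(triethylsilyloxy) compound | C=C1[C@H]2C[C@@H](O[Si](C)(C)C(C)(C)C)[C@@H]([C@H](C)OC(C)=O)[C@H]2[C@@H](CCOC(C)=O)[C@@H](O[Si](CC)(CC)CC)[C@@H]1OC(=O)C[C@@H](C)CC | intermediate
27 | 5α-[(3S)-3-methylpentanoyloxy]-6β-ol | C=C1[C@H]2C[C@@H](O[Si](C)(C)C(C)(C)C)[C@@H]([C@H](C)OC(C)=O)[C@H]2[C@@H](CCOC(C)=O)[C@@H](O)[C@@H]1OC(=O)C[C@@H](C)CC | intermediate
28 | (E)-3-methylpent-2-enoic acid | OC(=O)/C=C(\C)CC | starting material
29 | (E)-3-methylpent-2-enoic 2,4,6-trichlorobenzoic anhydride | CC/C(C)=C/C(=O)OC(=O)c1c(Cl)cc(Cl)cc1Cl | intermediate (not isolated)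
30 | diester with C9 acetate | C=C1[C@H]2C[C@@H](O[Si](C)(C)C(C)(C)C)[C@@H]([C@H](C)OC(C)=O)[C@H]2[C@@H](CCOC(C)=O)[C@@H](OC(=O)/C=C(\C)CC)[C@@H]1OC(=O)C[C@@H](C)CC | intermediate
31 | 7β-(2-hydroxyethyl) diester | C=C1[C@H]2C[C@@H](O[Si](C)(C)C(C)(C)C)[C@@H]([C@H](C)OC(C)=O)[C@H]2[C@@H](CCO)[C@@H](OC(=O)/C=C(\C)CC)[C@@H]1OC(=O)C[C@@H](C)CC | intermediate
32 | 7β-(2-oxoethyl) diester | C=C1[C@H]2C[C@@H](O[Si](C)(C)C(C)(C)C)[C@@H]([C@H](C)OC(C)=O)[C@H]2[C@@H](CC=O)[C@@H](OC(=O)/C=C(\C)CC)[C@@H]1OC(=O)C[C@@H](C)CC | intermediate
33 | 7β-(3-oxoprop-1-en-2-yl) diester | C=C1[C@H]2C[C@@H](O[Si](C)(C)C(C)(C)C)[C@@H]([C@H](C)OC(C)=O)[C@H]2[C@@H](C(=C)C=O)[C@@H](OC(=O)/C=C(\C)CC)[C@@H]1OC(=O)C[C@@H](C)CC | intermediate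
34 | 7β-(3-hydroxyprop-1-en-2-yl) diester | C=C1[C@H]2C[C@@H](O[Si](C)(C)C(C)(C)C)[C@@H]([C@H](C)OC(C)=O)[C@H]2[C@@H](C(=C)CO)[C@@H](OC(=O)/C=C(\C)CC)[C@@H]1OC(=O)C[C@@H](C)CC | intermediate
35 | 7β-[(2S)-2-(hydroxymethyl)oxiran-2-yl] diester | C=C1[C@H]2C[C@@H](O[Si](C)(C)C(C)(C)C)[C@@H]([C@H](C)OC(C)=O)[C@H]2[C@@H]([C@]2(CO)CO2)[C@@H](OC(=O)/C=C(\C)CC)[C@@H]1OC(=O)C[C@@H](C)CC | intermediate
36 | (2R)-oxirane-2-carboxylic acid | C=C1[C@H]2C[C@@H](O[Si](C)(C)C(C)(C)C)[C@@H]([C@H](C)OC(C)=O)[C@H]2[C@@H]([C@]2(C(=O)O)CO2)[C@@H](OC(=O)/C=C(\C)CC)[C@@H]1OC(=O)C[C@@H](C)CC | intermediate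
37 | methyl (2R)-oxirane-2-carboxylate, 2β-silyl ether | C=C1[C@H]2C[C@@H](O[Si](C)(C)C(C)(C)C)[C@@H]([C@H](C)OC(C)=O)[C@H]2[C@@H]([C@]2(C(=O)OC)CO2)[C@@H](OC(=O)/C=C(\C)CC)[C@@H]1OC(=O)C[C@@H](C)CC | intermediate
38 | 2β-alcohol | C=C1[C@H]2C[C@@H](O)[C@@H]([C@H](C)OC(C)=O)[C@H]2[C@@H]([C@]2(C(=O)OC)CO2)[C@@H](OC(=O)/C=C(\C)CC)[C@@H]1OC(=O)C[C@@H](C)CC | intermediate
39 | methyl (2R)-2-[(1R,3aS,5R,6R,7R,7aR)-1-[(1S)-1-acetoxyethyl]-6-[(2E)-3-methylpent-2-enoyloxy]-4-methylidene-5-[(3S)-3-methylpentanoyloxy]-2-oxooctahydro-1H-inden-7-yl]oxirane-2-carboxylate | C=C1[C@H]2CC(=O)[C@@H]([C@H](C)OC(C)=O)[C@H]2[C@@H]([C@]2(C(=O)OC)CO2)[C@@H](OC(=O)/C=C(\C)CC)[C@@H]1OC(=O)C[C@@H](C)CC | target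

**Step count and least certain steps**

Total: 28 steps. Longest linear sequence: 26 steps (1 → 39 through steps 1, 2, 4 and 6–28); steps 3 and 5 are side branches.

Step 8 (key step). What may go wrong: migration of the methylene C3 in place of C7a, or ionisation of the epoxide toward C10 with hydride shift. The rotamer that sets C2–C7a anti to C1–O pushes C10 toward the C7 chain, and the Lewis acid is partly tied up by the two free hydroxyls. Fallback: from 11, both hydroxyls are silylated (Me3SiCl, imidazole) to the bis(trimethylsilyl) ether F1, which is rearranged with TiCl4 at −78 °C (Suzuki–Tsuchihashi variant); the Lewis acid can then bind only the epoxide and the silyloxy group acts as the donor. Aqueous work-up returns 12.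

Step 4. What may go wrong: oligomerisation of cyclobutenone under the strongly acidic catalyst, or insufficient or reversed enantioselection. Fallback: the cycloaddition of 3 and 5 is run without catalyst at room temperature, giving 6 together with its enantiomer F2. Addition of the enantiopure reagent 9 as in step 6 then gives 10 and the diastereomeric adduct F3, which are separated by chromatography. The route resumes at 10, with the chiral-pool epoxide serving as resolving agent at the cost of half the material.

Step 6. What may go wrong: enolisation of the cyclobutanone by the hindered, basic carbanion, or decomposition of 9 before it adds. Fallback: from 6, (Z)-prop-1-enyllithium F4 (from (Z)-1-bromoprop-1-ene and t-BuLi), transmetallated with CeCl3, gives the (Z)-propenyl carbinol F5. A hydroxyl-directed, catalyst-controlled epoxidation (Hf(OtBu)4, a chiral bis-hydroxamic acid ligand, cumene hydroperoxide) gives the silyl-protected epoxy alcohol F6, and Bu4NF returns 11. The catalyst has to override the expected substrate preference, which is why this is the fallback and not the main route.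

Step 13. What may go wrong: loss of regiocontrol in the opening (attack at C6), acid-induced rearrangement of the epoxide, or epimerisation of the axial α-ketol at C6 under the amine. Fallback: from 17, acid hydrolysis (HClO4, aqueous THF) gives the 5α,6β-diol F7 by the same diaxial opening, and one equivalent of Dess–Martin periodinane oxidises the exposed C5 hydroxyl in preference to the shielded C6 hydroxyl, returning 19.

Step 17. What may go wrong: no activation of the hindered allylic alcohol, or allylic transposition and elimination in place of direct inversion. Fallback: from 23, the silyl ether is cleaved (HF·pyridine) to the hydroxy enone F8. Me4NBH(OAc)3 then delivers hydride from the C6 oxygen to the β face of the ketone, giving the 5α,6β-diol F9, whose less hindered allylic C5 hydroxyl is acylated with 25 (N-ethyl-N'-(3-dimethylaminopropyl)carbodiimide, DMAP, −20 °C) to reach 27.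

**Further compounds**

F1 | step 8 | bis(trimethylsilyl) ether of 11 | C[C@@H]1O[C@@H]1[C@@]2(O[Si](C)(C)C)C[C@@H]3CC=C[C@H](CCO[Si](C)(C)C)[C@H]23
F2 | step 4 | (1R,5R,6S)-5-[2-(tert-butyldimethylsilyloxy)ethyl]bicyclo[4.2.0]oct-3-en-7-one (enantiomer of 6) | O=C1C[C@H]2CC=C[C@@H](CCO[Si](C)(C)C(C)(C)C)[C@@H]12
F3 | step 4 | diastereomeric adduct of F2 with 9 | C[C@@H]1O[C@]1([Si](C)(C)C)[C@]2(O)C[C@H]3CC=C[C@@H](CCO[Si](C)(C)C(C)(C)C)[C@@H]23
F4 | step 6 | (Z)-prop-1-enyllithium | [Li]/C=C\C
F5 | step 6 | 5-[2-(tert-butyldimethylsilyloxy)ethyl]-7-[(Z)-prop-1-enyl]-cis-bicyclo[4.2.0]oct-3-en-7-ol | C/C=C\[C@@]1(O)C[C@@H]2CC=C[C@H](CCO[Si](C)(C)C(C)(C)C)[C@H]12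
F6 | step 6 | tert-butyldimethylsilyl ether of 11 at the primary hydroxyl | C[C@@H]1O[C@@H]1[C@@]2(O)C[C@@H]3CC=C[C@H](CCO[Si](C)(C)C(C)(C)C)[C@H]23
F7 | step 13 | 5α,6β-diol from 17 | C1[C@H]2C[C@@H](O[Si](C)(C)C(C)(C)C)[C@@H]([C@H](C)OC(C)=O)[C@H]2[C@@H](CCOC(C)=O)[C@@H](O)[C@@H]1O
F8 | step 17 | 6β-hydroxy-4-methylidene-5-ketone | C=C1[C@H]2C[C@@H](O[Si](C)(C)C(C)(C)C)[C@@H]([C@H](C)OC(C)=O)[C@H]2[C@@H](CCOC(C)=O)[C@@H](O)C1=O
F9 | step 17 | 4-methylidene-5α,6β-diol | C=C1[C@H]2C[C@@H](O[Si](C)(C)C(C)(C)C)[C@@H]([C@H](C)OC(C)=O)[C@H]2[C@@H](CCOC(C)=O)[C@@H](O)[C@@H]1O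
A1 | alternative 1 | cyclobutane photoadduct holding the cis-hydrindane | O1CCOC12[C@H]3C[C@H](O[Si](C)(C)C(C)(C)C)[C@@H]4[C@H]3[C@]5(C(=O)OC(C)(C)O[C@@]45C)[C@@H](O[Si](CC)(CC)CC)[C@@H]2OCc1ccccc1
A2 | alternative 2 | bridged bicyclo[2.2.2]octenone lactone | COC1(OC)C(=O)[C@H]2C3=C4C[C@H](O[Si](C)(C)C(C)(C)C)[C@H]3[C@H](C)OC(=O)[C@H]2[C@H](O[Si](C(C)C)(C(C)C)C(C)C)[C@H]14
A3 | alternative 3 | cis-hydrindanone with the acrylate at C7 and the silyl ether at C10 | C=C1[C@H]2CC(=O)[C@@H]([C@H](C)O[Si](C)(C)C(C)(C)C)[C@H]2[C@@H](C(=C)C(=O)OC)[C@@H](OC(=O)/C=C(\C)CC)[C@@H]1OC(=O)C[C@@H](C)CC
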